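**Plan**

- Cuts, in retrosynthetic order: (i) the ester C–O bond between the piperidine C3 oxygen and the 3,4-dimethoxybenzoyl group; (ii) the pyranone ring (O1–C2, C2–C3 and C4–C4a of the chromone), back to a 2,4,6-trimethoxyphenyl ring; (iii) the N-methyl group and the C3 oxygen, by functional-group change; (iv) C4–C5 and N1–C6 of the piperidine.
- Enabling feature: N1, C2, C3 and C4 of the piperidine, with the trioxygenated benzene ring on C4, are a latent 1-azabuta-1,3-diene (N1=C2–C3=C4–Ar, a cinnamaldehyde N-sulfonylimine). C5–C6 can therefore arrive as an electron-rich two-carbon dienophile in one [4+2] event.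
- Forward order: azadiene, then the piperidine ring (step 3), C3 ketone, cis-amino alcohol, N-methyl, acetophenone, pyranone ring, free phenols, ester.
- Stereochemistry: C4 is benzylic and alpha to the C3 ketone, hence configurationally labile. Both centres (3S,4R) are set together in step 7 by asymmetric transfer hydrogenation with dynamic kinetic resolution. No later step touches C3 or C4.

Key step: step 3

Remark: compounds 8 to 11 are racemic and their SMILES show one enantiomer where a relative configuration exists; the hand of the catalyst in step 7 is assigned by analogy with 2-arylcycloalkanones, and the mirror-image ligand would be used should the sense prove reversed.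

**Route**

Step 1
Reactants: 1 2,4,6-trimethoxybenzaldehyde; 2 (1,3-dioxolan-2-ylmethyl)triphenylphosphonium bromide
Product: 4 (E)-3-(2,4,6-trimethoxyphenyl)prop-2-enal, via vinyl dioxolane 3 (not isolated)
Conditions: KOtBu, THF, 0 °C to rt; then 2 M HCl, THF, rt
Reagents that add atoms: water, O
Why: Wittig olefination of the non-enolisable aldehyde with the acetal-masked formylmethyl ylide should give the vinyl dioxolane (no second homologation is possible), and aqueous acid then hydrolyses the acetal and equilibrates the alkene to the conjugated (E)-enal.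

Step 2
Reactants: 4 (E)-3-(2,4,6-trimethoxyphenyl)prop-2-enal; 5 4-methylbenzenesulfonamide
Product: 6 (E)-4-methyl-N-[(E)-3-(2,4,6-trimethoxyphenyl)prop-2-en-1-ylidene]benzenesulfonamide
Conditions: TiCl4, Et3N, CH2Cl2, 0 °C to rt
Reagents that add atoms: none
Why: Condensation of the aldehyde with the sulfonamide, with TiCl4 as activator and water scavenger, should give the (E)-N-sulfonyl aldimine, the thermodynamically preferred geometry, without touching the C=C bond.

Step 3
Reactants: 6 (E)-4-methyl-N-[(E)-3-(2,4,6-trimethoxyphenyl)prop-2-en-1-ylidene]benzenesulfonamide; 7 ethyl vinyl ether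
Product: 8 rac-(2S,4R)-2-ethoxy-1-(4-methylbenzenesulfonyl)-4-(2,4,6-trimethoxyphenyl)-1,2,3,4-tetrahydropyridine (2,4-cis)
Conditions: ethyl vinyl ether (20 equiv), CH2Cl2, 12 kbar, 25 °C
Reagents that add atoms: none
Why: This is an inverse-electron-demand hetero-Diels–Alder reaction in which the N-sulfonyl group lowers the LUMO of the 1-azadiene N=C–C=C(Ar), so that the aryl-bearing terminus (largest LUMO coefficient) bonds to the CH2 carbon of the enol ether (largest HOMO coefficient) and nitrogen bonds to the oxygen-bearing carbon, giving the C4–C5 and N–C6 bonds of the piperidine in one concerted, asynchronous step. The closest known reaction type is the [4+2] cycloaddition of N-sulfonyl-1-aza-1,3-butadienes derived from cinnamaldehydes with vinyl ethers, which is accelerated by pressure. The tetrahydropyridine ring closes by a suprafacial [4π+2π] cycloaddition through a boat-like endo transition state and not by cyclisation of an open-chain intermediate. Two stereocentres form, the ethoxy-bearing carbon cis to the aryl-bearing carbon through the endo preference of the alkoxy group, and no absolute control is sought because the acetal centre is removed in step 4 and the aryl-bearing centre is reset in step 7. The step needs periselectivity for the N=C–C=C system over [2+2] addition at C=N and head-to-tail regiochemistry, and both are secured by the (E,E) geometry, which lets the diene reach the s-cis form with aryl and sulfonyl groups outside, and by the polarisation that the sulfonyl group imposes. Pressure is chosen because the two ortho-methoxy groups screen the aryl-bearing terminus and the donor ring raises the LUMO.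

Step 4
Reactants: 8 rac-(2S,4R)-2-ethoxy-1-(4-methylbenzenesulfonyl)-4-(2,4,6-trimethoxyphenyl)-1,2,3,4-tetrahydropyridine
Product: 9 rac-1-(4-methylbenzenesulfonyl)-4-(2,4,6-trimethoxyphenyl)-1,2,3,4-tetrahydropyridine
Conditions: Et3SiH (5 equiv), BF3·OEt2, CH2Cl2, −78 °C
Reagents that add atoms: none
Why: Lewis-acid ionisation of the N-sulfonyl N,O-acetal to an N-sulfonyliminium ion and hydride capture from the silane (ionic reduction) should remove the ethoxy group, while the enesulfonamide C=C bond survives in the absence of a protic acid and excess silane outruns Friedel–Crafts capture by the electron-rich ring.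

Step 5
Reactants: 9 rac-1-(4-methylbenzenesulfonyl)-4-(2,4,6-trimethoxyphenyl)-1,2,3,4-tetrahydropyridine
Product: 10 rac-(3R,4R)-1-(4-methylbenzenesulfonyl)-4-(2,4,6-trimethoxyphenyl)piperidin-3-ol (trans)
Conditions: BH3·THF, THF, 0 °C to rt; then NaOH, H2O2, H2O, 0 °C
Reagents that add atoms: hydrogen peroxide, OO
Why: Hydroboration–oxidation of the enesulfonamide should place boron, and then oxygen, on the carbon beta to nitrogen (C3) for electronic reasons and anti to the C4 aryl group; the relative configuration is of no consequence because C3 is oxidised in step 6.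

Step 6
Reactants: 10 rac-(3R,4R)-1-(4-methylbenzenesulfonyl)-4-(2,4,6-trimethoxyphenyl)piperidin-3-ol
Product: 11 rac-1-(4-methylbenzenesulfonyl)-4-(2,4,6-trimethoxyphenyl)piperidin-3-one
Conditions: Dess–Martin periodinane, NaHCO3, CH2Cl2, rt
Reagents that add atoms: none
Why: Dess–Martin oxidation of the secondary alcohol under buffered conditions should give the alpha-aryl ketone, in which C4 is enolisable, as step 7 requires.

Step 7
Reactants: 11 rac-1-(4-methylbenzenesulfonyl)-4-(2,4,6-trimethoxyphenyl)piperidin-3-one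
Product: 12 (3S,4R)-1-(4-methylbenzenesulfonyl)-4-(2,4,6-trimethoxyphenyl)piperidin-3-ol (cis)
Conditions: RuCl[(R,R)-TsDPEN](p-cymene) (2 mol %), HCO2H/Et3N (1:1), DMF, 40 °C
Reagents that add atoms: none
Why: Noyori–Ikariya asymmetric transfer hydrogenation with dynamic kinetic resolution: C4 racemises through the enol in the amine buffer faster than the ketone is reduced, and the chiral Ru–H/N–H catalyst should reduce one enantiomer with equatorial hydride delivery anti to the aryl group, which sets C3 (S) and C4 (R) together as the cis alcohol.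

Step 8
Reactants: 12 (3S,4R)-1-(4-methylbenzenesulfonyl)-4-(2,4,6-trimethoxyphenyl)piperidin-3-ol
Product: 13 (3S,4R)-4-(2,4,6-trimethoxyphenyl)piperidin-3-ol
Conditions: NaC10H8 (sodium naphthalenide), THF, −78 °C; then H2O
Reagents that add atoms: none
Why: Single-electron reductive cleavage of the N–S bond of the arenesulfonamide should free the secondary amine; the aryl methyl ethers and the alkoxide are inert at −78 °C and no stereocentre is involved.

Step 9
Reactants: 13 (3S,4R)-4-(2,4,6-trimethoxyphenyl)piperidin-3-ol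
Product: 14 (3S,4R)-1-methyl-4-(2,4,6-trimethoxyphenyl)piperidin-3-ol
Conditions: aq. HCHO, NaBH(OAc)3, AcOH (cat.), ClCH2CH2Cl, rt
Reagents that add atoms: formaldehyde, C=O
Why: Reductive amination (iminium formation, then hydride transfer from the triacetoxyborohydride) should methylate nitrogen under near-neutral conditions that avoid acid-promoted hydroxymethylation of the electron-rich ring.

Step 10
Reactants: 14 (3S,4R)-1-methyl-4-(2,4,6-trimethoxyphenyl)piperidin-3-ol
Product: 15 (3S,4R)-4-(3-acetyl-2-hydroxy-4,6-dimethoxyphenyl)-1-methylpiperidin-3-yl acetate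
Conditions: Ac2O, BF3·OEt2, CH2Cl2, 0 °C to rt; aq. Na2CO3 work-up
Reagents that add atoms: acetic anhydride, CC(=O)OC(C)=O
Why: Friedel–Crafts acetylation at one of the two equivalent free ring positions, O-acetylation of the alcohol and BF3-assisted cleavage of the most crowded methyl ether (the one between the new acetyl group and the piperidinyl carbon, held in a chelate with the ketone) should give the ortho-hydroxyacetophenone with the phenol where the pyranone oxygen is needed.

Step 11
Reactants: 15 (3S,4R)-4-(3-acetyl-2-hydroxy-4,6-dimethoxyphenyl)-1-methylpiperidin-3-yl acetate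
Product: 17 8-[(3S,4R)-3-hydroxy-1-methylpiperidin-4-yl]-5,7-dimethoxy-2-methyl-4H-chromen-4-one, via diketone 16 (not isolated)
Conditions: NaH, EtOAc (excess), THF, reflux; then conc. HCl, rt
Reagents that add atoms: ethyl acetate, CCOC(C)=O
Why: Claisen condensation of the methyl ketone enolate with ethyl acetate should give the 1,3-diketone, and acid then closes the pyranone ring by attack of the ortho phenol on the distal carbonyl and loss of water, the O-acetyl group being cleaved on the way.

Step 12
Reactants: 17 8-[(3S,4R)-3-hydroxy-1-methylpiperidin-4-yl]-5,7-dimethoxy-2-methyl-4H-chromen-4-one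
Product: 18 5,7-dihydroxy-8-[(3S,4R)-3-hydroxy-1-methylpiperidin-4-yl]-2-methyl-4H-chromen-4-one (rohitukine)
Conditions: pyridine hydrochloride (melt), 180 °C
Reagents that add atoms: none
Why: Nucleophilic demethylation of both protonated aryl methyl ethers by chloride in molten pyridinium chloride should free the two phenols; the chromone and the amino alcohol carry no group that is labile under these conditions and C3 and C4 are not involved.

Step 13
Reactants: 18 rohitukine; 19 3,4-dimethoxybenzoyl chloride
Product: 21 chrotacumine D, via bis-ester 20 (not isolated)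
Conditions: 19 (2.5 equiv), Et3N, DMAP (cat.), CH2Cl2, 0 °C to rt; then MeOH, K2CO3 (0.3 equiv), 0 °C
Reagents that add atoms: none
Why: DMAP-catalysed acylation should esterify the C7 phenol and the secondary alcohol (the chelated C5 hydroxyl is the least nucleophilic), and brief methanolysis then removes only the aryl ester, an activated ester of an acidic chromone phenol, while the hindered secondary alkyl benzoate survives.

**Compound list**

1 | 2,4,6-trimethoxybenzaldehyde | COc1cc(OC)c(C=O)c(OC)c1 | starting material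
2 | (1,3-dioxolan-2-ylmethyl)triphenylphosphonium bromide | [Br-].c1ccc([P+](CC2OCCO2)(c2ccccc2)c2ccccc2)cc1 | starting material
3 | 2-[2-(2,4,6-trimethoxyphenyl)ethenyl]-1,3-dioxolane (E/Z mixture) | COc1cc(OC)c(C=CC2OCCO2)c(OC)c1 | intermediate
4 | (E)-3-(2,4,6-trimethoxyphenyl)prop-2-enal | COc1cc(OC)c(/C=C/C=O)c(OC)c1 | intermediate
5 | 4-methylbenzenesulfonamide | Cc1ccc(S(N)(=O)=O)cc1 | starting material
6 | (E)-4-methyl-N-[(E)-3-(2,4,6-trimethoxyphenyl)prop-2-en-1-ylidene]benzenesulfonamide | COc1cc(OC)c(/C=C/C=N/S(=O)(=O)c2ccc(C)cc2)c(OC)c1 | intermediate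
7 | ethyl vinyl ether | C=COCC | starting material
8 | rac-(2S,4R)-2-ethoxy-1-(4-methylbenzenesulfonyl)-4-(2,4,6-trimethoxyphenyl)-1,2,3,4-tetrahydropyridine (2,4-cis) | CCO[C@H]1C[C@@H](c2c(OC)cc(OC)cc2OC)C=CN1S(=O)(=O)c1ccc(C)cc1 | intermediate
9 | rac-1-(4-methylbenzenesulfonyl)-4-(2,4,6-trimethoxyphenyl)-1,2,3,4-tetrahydropyridine | COc1cc(OC)c(C2CCN(S(=O)(=O)c3ccc(C)cc3)C=C2)c(OC)c1 | intermediate
10 | rac-(3R,4R)-1-(4-methylbenzenesulfonyl)-4-(2,4,6-trimethoxyphenyl)piperidin-3-ol (trans) | O[C@H]1CN(S(=O)(=O)c2ccc(C)cc2)CC[C@@H]1c1c(OC)cc(OC)cc1OC | intermediate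
11 | rac-1-(4-methylbenzenesulfonyl)-4-(2,4,6-trimethoxyphenyl)piperidin-3-one | O=C1CN(S(=O)(=O)c2ccc(C)cc2)CCC1c1c(OC)cc(OC)cc1OC | intermediate
12 | (3S,4R)-1-(4-methylbenzenesulfonyl)-4-(2,4,6-trimethoxyphenyl)piperidin-3-ol | O[C@@H]1CN(S(=O)(=O)c2ccc(C)cc2)CC[C@@H]1c1c(OC)cc(OC)cc1OC | intermediate
13 | (3S,4R)-4-(2,4,6-trimethoxyphenyl)piperidin-3-ol | O[C@@H]1CNCC[C@@H]1c1c(OC)cc(OC)cc1OC | intermediate
14 | (3S,4R)-1-methyl-4-(2,4,6-trimethoxyphenyl)piperidin-3-ol | O[C@@H]1CN(C)CC[C@@H]1c1c(OC)cc(OC)cc1OC | intermediate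
15 | (3S,4R)-4-(3-acetyl-2-hydroxy-4,6-dimethoxyphenyl)-1-methylpiperidin-3-yl acetate | CC(=O)O[C@@H]1CN(C)CC[C@@H]1c1c(O)c(C(C)=O)c(OC)cc1OC | intermediate
16 | 1-{2-hydroxy-3-[(3S,4R)-3-hydroxy-1-methylpiperidin-4-yl]-4,6-dimethoxyphenyl}butane-1,3-dione | O[C@@H]1CN(C)CC[C@@H]1c1c(O)c(C(=O)CC(C)=O)c(OC)cc1OC | intermediate
17 | 8-[(3S,4R)-3-hydroxy-1-methylpiperidin-4-yl]-5,7-dimethoxy-2-methyl-4H-chromen-4-one | O[C@@H]1CN(C)CC[C@@H]1c1c(OC)cc(OC)c2c(=O)cc(C)oc12 | intermediate
18 | 5,7-dihydroxy-8-[(3S,4R)-3-hydroxy-1-methylpiperidin-4-yl]-2-methyl-4H-chromen-4-one (rohitukine) | O[C@@H]1CN(C)CC[C@@H]1c1c(O)cc(O)c2c(=O)cc(C)oc12 | intermediate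
19 | 3,4-dimethoxybenzoyl chloride | COc1ccc(C(Cl)=O)cc1OC | starting material
20 | (3S,4R)-4-{7-[(3,4-dimethoxybenzoyl)oxy]-5-hydroxy-2-methyl-4-oxo-4H-chromen-8-yl}-1-methylpiperidin-3-yl 3,4-dimethoxybenzoate | COc1ccc(C(=O)O[C@@H]2CN(C)CC[C@@H]2c2c(OC(=O)c3ccc(OC)c(OC)c3)cc(O)c3c(=O)cc(C)oc23)cc1OC | intermediate
21 | (3S,4R)-4-(5,7-dihydroxy-2-methyl-4-oxo-4H-chromen-8-yl)-1-methylpiperidin-3-yl 3,4-dimethoxybenzoate (chrotacumine D) | COc1ccc(C(=O)O[C@@H]2CN(C)CC[C@@H]2c2c(O)cc(O)c3c(=O)cc(C)oc23)cc1OC | target

**Step count and risks**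

Total step count: 13. Longest linear sequence: 13 steps (from 1).

Steps most likely to fail:

1. Step 3. The cycloaddition may stall because the two ortho-methoxy groups screen both faces of the aryl-bearing terminus and the donor ring raises the LUMO, so that hydrolysis of the sulfonylimine or polymerisation of the vinyl ether takes over. Fallback, setting out from 6: the nucleophile is changed to a HOMO-raised enamine. Acetaldehyde (5 equiv) with (S)-α,α-diphenylprolinol trimethylsilyl ether (20 mol %) and benzoic acid in MeCN/H2O at rt should add through its enamine to the aryl-bearing carbon (Michael addition), and the sulfonamide nitrogen then closes onto the released aldehyde to give the hemiaminal 4-(2,4,6-trimethoxyphenyl)-1-(4-methylbenzenesulfonyl)-1,2,3,4-tetrahydropyridin-2-ol F1. Et3SiH and BF3·OEt2 in CH2Cl2 at −78 °C then remove the hydroxyl group, and the route is rejoined at 9.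

2. Step 7. Enolisation of the hindered ketone may be slower than its reduction (incomplete dynamic resolution), or the catalyst may discriminate poorly between the two faces. Fallback, setting out from 11: LiBH(s-Bu)3 in THF at −78 °C should give, by equatorial hydride attack, racemic cis-1-(4-methylbenzenesulfonyl)-4-(2,4,6-trimethoxyphenyl)piperidin-3-ol F2. Esterification with (S)-2-methoxy-2-phenylacetic acid (EDC·HCl, DMAP, CH2Cl2) gives two diastereomeric esters, the (3S,4R)-piperidinyl (2S)-2-methoxy-2-phenylacetate F3 and the (3R,4S)-piperidinyl (2S)-2-methoxy-2-phenylacetate F4, which are separated by chromatography or crystallisation. K2CO3 in MeOH cleaves F3 and the route is rejoined at 12.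

3. Step 13. The hindered axial alcohol may acylate incompletely, or the methanolysis may also remove the wanted ester through assistance by the neighbouring amine. Fallback, setting out from 18: TBSCl and imidazole in DMF at 0 °C should silylate the acidic C7 phenol selectively to give 7-[(tert-butyldimethylsilyl)oxy]-5-hydroxy-8-[(3S,4R)-3-hydroxy-1-methylpiperidin-4-yl]-2-methyl-4H-chromen-4-one F5. Acylation with 19 (Et3N, DMAP, CH2Cl2) gives (3S,4R)-4-{7-[(tert-butyldimethylsilyl)oxy]-5-hydroxy-2-methyl-4-oxo-4H-chromen-8-yl}-1-methylpiperidin-3-yl 3,4-dimethoxybenzoate F6, and HF·pyridine in THF at 0 °C removes the silyl group to reach 21.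

**Further compounds**

F1 | step 3 | 4-(2,4,6-trimethoxyphenyl)-1-(4-methylbenzenesulfonyl)-1,2,3,4-tetrahydropyridin-2-ol (mixture of stereoisomers) | OC1CC(c2c(OC)cc(OC)cc2OC)C=CN1S(=O)(=O)c1ccc(C)cc1
F2 | step 7 | racemic cis-1-(4-methylbenzenesulfonyl)-4-(2,4,6-trimethoxyphenyl)piperidin-3-ol (1:1 mixture of 12 and its enantiomer) | O[C@@H]1CN(S(=O)(=O)c2ccc(C)cc2)CC[C@@H]1c1c(OC)cc(OC)cc1OC.O[C@H]1CN(S(=O)(=O)c2ccc(C)cc2)CC[C@H]1c1c(OC)cc(OC)cc1OC
F3 | step 7 | (3S,4R)-1-(4-methylbenzenesulfonyl)-4-(2,4,6-trimethoxyphenyl)piperidin-3-yl (2S)-2-methoxy-2-phenylacetate | CO[C@H](C(=O)O[C@@H]1CN(S(=O)(=O)c2ccc(C)cc2)CC[C@@H]1c1c(OC)cc(OC)cc1OC)c1ccccc1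
F4 | step 7 | (3R,4S)-1-(4-methylbenzenesulfonyl)-4-(2,4,6-trimethoxyphenyl)piperidin-3-yl (2S)-2-methoxy-2-phenylacetate | CO[C@H](C(=O)O[C@H]1CN(S(=O)(=O)c2ccc(C)cc2)CC[C@H]1c1c(OC)cc(OC)cc1OC)c1ccccc1
F5 | step 13 | 7-[(tert-butyldimethylsilyl)oxy]-5-hydroxy-8-[(3S,4R)-3-hydroxy-1-methylpiperidin-4-yl]-2-methyl-4H-chromen-4-one | O[C@@H]1CN(C)CC[C@@H]1c1c(O[Si](C)(C)C(C)(C)C)cc(O)c2c(=O)cc(C)oc12
F6 | step 13 | (3S,4R)-4-{7-[(tert-butyldimethylsilyl)oxy]-5-hydroxy-2-methyl-4-oxo-4H-chromen-8-yl}-1-methylpiperidin-3-yl 3,4-dimethoxybenzoate | COc1ccc(C(=O)O[C@@H]2CN(C)CC[C@@H]2c2c(O[Si](C)(C)C(C)(C)C)cc(O)c3c(=O)cc(C)oc23)cc1OC
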